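**Plan**

1. Retrosynthesis: the two O-benzyl helpers are removed first. The C7–C8 bond of the pentadecyl chain is then cut into two carboxylic acids, each one carbon longer than its half (nonanoic acid and an 8-aryl-7-(benzyloxy)octanoic acid), both as N-acyloxyphthalimides. Last, aryl–C1 is cut to an aryl Grignard reagent and (S)-1,2-epoxyoct-7-ene, whose vinyl group is the masked carboxyl.
2. Forward: no ring is formed and the chain is joined from the aryl end. Epoxide resolution, aryl–C1 bond by Cu-catalysed epoxide opening, O-benzylation, alkene → C8 acid → redox-active ester, cathodic Ni-catalysed doubly decarboxylative C7–C8 coupling with the nonanoic ester, one hydrogenolysis.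
3. Enabling feature: C7 and C8 are both primary CH2 carbons in the unbranched, unfunctionalised polymethylene part of the chain, five carbons beyond the C2 carbinol and remote from the benzene ring. Each can therefore be generated as an unbiased primary alkyl radical by loss of CO2 from a simple acid, and joining them cannot touch C2. The electron-rich 3,5-dioxygenated benzene ring is the reason the decarboxylation is run reductively at a cathode and not oxidatively (Kolbe).
4. Stereochemistry: the single stereocentre, C2 (S), comes from hydrolytic kinetic resolution of racemic 1,2-epoxyoct-7-ene; no bond to C2 is broken afterwards.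

Key step: step 9

Remark: the SMILES is read as (S)-1-(3-hydroxy-5-methoxyphenyl)pentadecan-2-ol (chain numbered from the benzylic carbon, C1); racemic 1,2-epoxyoct-7-ene, 3-bromo-5-methoxyphenol and nonanoic acid are taken as commercial.

**Route**

Step 1
Reactants: 1 rac-2-(hex-5-en-1-yl)oxirane (racemic 1,2-epoxyoct-7-ene)
Product: 2 (S)-2-(hex-5-en-1-yl)oxirane
Conditions: (S,S)-(salen)Co(III)OAc (0.5 mol%), H2O (0.55 equiv), THF (minimal), 0 °C → rt; distillation
Reagents that add atoms: none
Why: Jacobsen hydrolytic kinetic resolution: the (S,S)-cobalt salen complex should hydrate the (R)-epoxide much faster than the (S)-epoxide, so that unreacted (S)-2 is recovered and carries the only stereocentre of the route.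

Step 2
Reactants: 3 3-bromo-5-methoxyphenol
Product: 4 1-(benzyloxy)-3-bromo-5-methoxybenzene
Conditions: BnBr, K2CO3, DMF, rt
Reagents that add atoms: benzyl bromide, BrCc1ccccc1
Why: Williamson ether synthesis on the phenoxide, which masks the acidic O–H before Grignard formation and can be removed at the end without touching the methyl ether.

Step 3
Reactants: 4 1-(benzyloxy)-3-bromo-5-methoxybenzene; 2 (S)-2-(hex-5-en-1-yl)oxirane
Product: 6 (S)-1-[3-(benzyloxy)-5-methoxyphenyl]oct-7-en-2-ol, via aryl Grignard reagent 5 (not isolated)
Conditions: Mg, THF, 45 °C; then CuI (10 mol%), 2, THF, −30 → 0 °C; aq. NH4Cl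
Reagents that add atoms: none
Why: Copper-catalysed SN2 opening of a terminal epoxide by an aryl Grignard reagent at the unsubstituted carbon; the C2–O bond is not involved, so the (S) configuration of 2 should pass unchanged into 6.

Step 4
Reactants: 6 (S)-1-[3-(benzyloxy)-5-methoxyphenyl]oct-7-en-2-ol
Product: 7 (S)-1-(benzyloxy)-3-[2-(benzyloxy)oct-7-en-1-yl]-5-methoxybenzene
Conditions: NaH, BnBr, Bu4NI (cat.), THF/DMF, 0 °C → rt
Reagents that add atoms: benzyl bromide, BrCc1ccccc1
Why: Williamson benzylation of the sodium alkoxide; the second benzyl group shields the carbinol during the oxidations and leaves in the same final hydrogenolysis as the first.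

Step 5
Reactants: 7 (S)-1-(benzyloxy)-3-[2-(benzyloxy)oct-7-en-1-yl]-5-methoxybenzene
Product: 9 (S)-7-(benzyloxy)-8-[3-(benzyloxy)-5-methoxyphenyl]octan-1-ol, via B-alkyl-9-BBN 8 (not isolated)
Conditions: 9-BBN, THF, 0 °C → rt; then 3 M NaOH, 30% H2O2, 0 °C → rt
Reagents that add atoms: hydrogen peroxide, OO
Why: Hydroboration–oxidation: 9-BBN should place boron on the terminal carbon only, and alkaline peroxide replaces boron by hydroxyl without effect on the ethers or the remote stereocentre.

Step 6
Reactants: 9 (S)-7-(benzyloxy)-8-[3-(benzyloxy)-5-methoxyphenyl]octan-1-ol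
Product: 11 (S)-7-(benzyloxy)-8-[3-(benzyloxy)-5-methoxyphenyl]octanoic acid, via aldehyde 10 (not isolated)
Conditions: TEMPO (0.2 equiv), PhI(OAc)2 (2.2 equiv), MeCN/H2O 1:1, rt
Reagents that add atoms: water, O
Why: Oxoammonium (TEMPO) oxidation with PhI(OAc)2 as terminal oxidant should take the primary alcohol through aldehyde 10 and its hydrate to the acid under near-neutral conditions that benzyl ethers tolerate.

Step 7
Reactants: 11 (S)-7-(benzyloxy)-8-[3-(benzyloxy)-5-methoxyphenyl]octanoic acid
Product: 12 1,3-dioxoisoindolin-2-yl (S)-7-(benzyloxy)-8-[3-(benzyloxy)-5-methoxyphenyl]octanoate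
Conditions: N-hydroxyphthalimide, DIC, DMAP (cat.), CH2Cl2, rt
Reagents that add atoms: N-hydroxyphthalimide, ON1C(=O)c2ccccc2C1=O
Why: Carbodiimide (Steglich-type) esterification with N-hydroxyphthalimide, which installs the redox-active leaving group needed for reductive decarboxylation.

Step 8
Reactants: 13 nonanoic acid
Product: 14 1,3-dioxoisoindolin-2-yl nonanoate
Conditions: N-hydroxyphthalimide, DIC, DMAP (cat.), CH2Cl2, rt
Reagents that add atoms: N-hydroxyphthalimide, ON1C(=O)c2ccccc2C1=O
Why: The same carbodiimide esterification turns the cheap C9 acid into the redox-active partner that delivers the octyl half.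

Step 9
Reactants: 12 1,3-dioxoisoindolin-2-yl (S)-7-(benzyloxy)-8-[3-(benzyloxy)-5-methoxyphenyl]octanoate; 14 1,3-dioxoisoindolin-2-yl nonanoate (3 equiv)
Product: 17 (S)-1-(benzyloxy)-3-[2-(benzyloxy)pentadecyl]-5-methoxybenzene, via primary C7 radical 15 (not isolated), via octyl radical 16 (not isolated)
Conditions: NiCl2·6H2O (20 mol%), 2,2':6',2''-terpyridine (20 mol%), AgNO3 (0.3 equiv), LiBr, NMP, Mg(+)/RVC(−), constant current, rt; 1 M HCl work-up
Reagents that add atoms: none
Why: Nickel-mediated single-electron reduction at the cathode turns each N-acyloxyphthalimide into a radical anion that loses phthalimide anion and CO2 to leave the primary C7 radical 15 and the octyl radical 16; terpyridine-ligated nickel captures one radical and then the other, and the dialkylnickel(III) species reductively eliminates the C7–C8 bond, with the Mg anode supplying the electrons. The closest known reaction type is the nickel-electrocatalytic doubly decarboxylative C(sp3)–C(sp3) coupling of two redox-active esters, a reductive relative of the mixed Kolbe electrolysis and a union of two carbons of like (electrophilic) polarity. No ring is closed and no stereocentre is made; C2 lies five carbons from the radical site, none of its bonds is broken, and the only conceivable scrambling path, 1,6-hydrogen transfer from C2–H to the C7 radical, should be slow relative to capture by nickel. The step needs cross-coupling to win over homo-coupling between two primary radicals of equal reactivity, which is secured statistically by the 3 equiv of cheap ester 14, whose own dimer is a non-polar hydrocarbon removed by chromatography. It also needs chemoselectivity for the two ester groups, which is secured by working at the cathode: the electron-rich 1,3-dioxygenated benzene ring, which would be oxidised at a Kolbe anode, and both benzyl ethers should be inert at the potential that reduces the phthalimide esters.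

Step 10
Reactants: 17 (S)-1-(benzyloxy)-3-[2-(benzyloxy)pentadecyl]-5-methoxybenzene
Product: 18 (S)-1-(3-hydroxy-5-methoxyphenyl)pentadecan-2-ol (CNP0319653.1)
Conditions: H2 (1 atm), Pd(OH)2/C, EtOAc/EtOH, rt
Reagents that add atoms: none
Why: Catalytic hydrogenolysis should cleave the aryl benzyl ether and the secondary alkyl benzyl ether together, while the aryl methyl ether, the homobenzylic C–O bond and the stereocentre are not affected.

**Compound list**

1 | rac-2-(hex-5-en-1-yl)oxirane (racemic 1,2-epoxyoct-7-ene) | C=CCCCCC1CO1 | starting material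
2 | (S)-2-(hex-5-en-1-yl)oxirane | C=CCCCC[C@H]1CO1 | intermediate
3 | 3-bromo-5-methoxyphenol | COc1cc(O)cc(Br)c1 | starting material
4 | 1-(benzyloxy)-3-bromo-5-methoxybenzene | COc1cc(Br)cc(OCc2ccccc2)c1 | intermediate
5 | [3-(benzyloxy)-5-methoxyphenyl]magnesium bromide | COc1cc([Mg]Br)cc(OCc2ccccc2)c1 | intermediate (not isolated)
6 | (S)-1-[3-(benzyloxy)-5-methoxyphenyl]oct-7-en-2-ol | C=CCCCC[C@H](O)Cc1cc(OC)cc(OCc2ccccc2)c1 | intermediate
7 | (S)-1-(benzyloxy)-3-[2-(benzyloxy)oct-7-en-1-yl]-5-methoxybenzene | C=CCCCC[C@H](OCc1ccccc1)Cc1cc(OC)cc(OCc2ccccc2)c1 | intermediate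
8 | 9-[(S)-7-(benzyloxy)-8-[3-(benzyloxy)-5-methoxyphenyl]octyl]-9-borabicyclo[3.3.1]nonane | C1CCC2CCCC1B2CCCCCC[C@H](OCc1ccccc1)Cc1cc(OC)cc(OCc2ccccc2)c1 | intermediate (not isolated)
9 | (S)-7-(benzyloxy)-8-[3-(benzyloxy)-5-methoxyphenyl]octan-1-ol | OCCCCCC[C@H](OCc1ccccc1)Cc1cc(OC)cc(OCc2ccccc2)c1 | intermediate
10 | (S)-7-(benzyloxy)-8-[3-(benzyloxy)-5-methoxyphenyl]octanal | O=CCCCCC[C@H](OCc1ccccc1)Cc1cc(OC)cc(OCc2ccccc2)c1 | intermediate (not isolated)
11 | (S)-7-(benzyloxy)-8-[3-(benzyloxy)-5-methoxyphenyl]octanoic acid | OC(=O)CCCCC[C@H](OCc1ccccc1)Cc1cc(OC)cc(OCc2ccccc2)c1 | intermediate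
12 | 1,3-dioxoisoindolin-2-yl (S)-7-(benzyloxy)-8-[3-(benzyloxy)-5-methoxyphenyl]octanoate | O=C(CCCCC[C@H](OCc1ccccc1)Cc1cc(OC)cc(OCc2ccccc2)c1)ON1C(=O)c2ccccc2C1=O | intermediate
13 | nonanoic acid | CCCCCCCCC(=O)O | starting material
14 | 1,3-dioxoisoindolin-2-yl nonanoate | CCCCCCCCC(=O)ON1C(=O)c2ccccc2C1=O | intermediate
15 | (S)-6-(benzyloxy)-7-[3-(benzyloxy)-5-methoxyphenyl]heptyl radical | [CH2]CCCC[C@H](OCc1ccccc1)Cc1cc(OC)cc(OCc2ccccc2)c1 | intermediate (not isolated)
16 | octyl radical | [CH2]CCCCCCC | intermediate (not isolated)
17 | (S)-1-(benzyloxy)-3-[2-(benzyloxy)pentadecyl]-5-methoxybenzene | CCCCCCCCCCCCC[C@H](OCc1ccccc1)Cc1cc(OC)cc(OCc2ccccc2)c1 | intermediate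
18 | (S)-1-(3-hydroxy-5-methoxyphenyl)pentadecan-2-ol (CNP0319653.1) | CCCCCCCCCCCCC[C@H](O)Cc1cc(O)cc(OC)c1 | target

**Summary**

Total step count: 10. Longest linear sequence: 8 steps (1, 3, 4, 5, 6, 7, 9, 10); steps 2 and 8 prepare the side partners.

Steps most likely to fail:

Step 9 (key coupling). The two primary radicals are equally reactive, so material may leak into homo-dimerisation of the valuable half. The alkylnickel intermediate may also be reduced or undergo β-hydride elimination before the second radical arrives, and the redox-active ester may hydrolyse in the hygroscopic medium. The fallback makes the same C7–C8 connection by carbonyl olefination and sets out from 7. Lemieux–Johnson cleavage of the terminal alkene (OsO4 cat., NaIO4, 2,6-lutidine, dioxane/H2O) should give (S)-6-(benzyloxy)-7-[3-(benzyloxy)-5-methoxyphenyl]heptanal F1. Octyltriphenylphosphonium bromide with NaHMDS in THF at −78 °C gives octylidenetriphenylphosphorane F2, whose Wittig reaction with F1 should give (S,Z)-1-(benzyloxy)-3-[2-(benzyloxy)pentadec-7-en-1-yl]-5-methoxybenzene F3. Hydrogenation over Pd(OH)2/C saturates the alkene and removes both benzyl groups in one operation, so the fallback rejoins the route at 18.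

Step 3 (aryl Grignard opening of the epoxide). Aryl transfer from copper to an unactivated monoalkyl epoxide may be slow, which gives magnesium bromide time to open the epoxide to a bromohydrin; biaryl formation during Grignard generation is a second loss. The fallback takes the stereocentre from the chiral pool and lets an alkyl Grignard reagent do the second opening; it sets out from 4. Grignard reagent 5 with commercial (R)-epichlorohydrin and CuI (cat.) in THF at −40 °C should give (R)-1-[3-(benzyloxy)-5-methoxyphenyl]-3-chloropropan-2-ol F4. Ring closure with NaOH in Et2O/H2O gives (R)-2-[3-(benzyloxy)-5-methoxybenzyl]oxirane F5. Commercial pent-4-enylmagnesium bromide with CuI (cat.) at −30 °C opens F5 at the terminal carbon, and the fallback rejoins the route at 6 (step 1 is then not needed).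

Step 6 (alcohol to acid). The iodine(III) and oxoammonium oxidants may attack the activated ring positions between the two oxygens or oxidise a benzylic ether CH2 during the long second oxidation stage. The fallback separates the two oxidation levels and uses oxidants of a different class; it sets out from 9. Parikh–Doering oxidation (SO3·pyridine, DMSO, iPr2NEt, CH2Cl2, 0 °C) gives aldehyde 10, now isolated. Pinnick oxidation (NaClO2, NaH2PO4, t-BuOH/H2O) with a large excess of 2-methyl-2-butene, which traps hypochlorous acid before it can chlorinate the ring, then gives the acid, and the fallback rejoins the route at 11.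

**Further compounds**

F1 | step 9 | (S)-6-(benzyloxy)-7-[3-(benzyloxy)-5-methoxyphenyl]heptanal | O=CCCCC[C@H](OCc1ccccc1)Cc1cc(OC)cc(OCc2ccccc2)c1
F2 | step 9 | octylidenetriphenylphosphorane | CCCCCCCC=P(c1ccccc1)(c1ccccc1)c1ccccc1
F3 | step 9 | (S,Z)-1-(benzyloxy)-3-[2-(benzyloxy)pentadec-7-en-1-yl]-5-methoxybenzene | CCCCCCC/C=C\CCCC[C@H](OCc1ccccc1)Cc1cc(OC)cc(OCc2ccccc2)c1
F4 | step 3 | (R)-1-[3-(benzyloxy)-5-methoxyphenyl]-3-chloropropan-2-ol | ClC[C@H](O)Cc1cc(OC)cc(OCc2ccccc2)c1
F5 | step 3 | (R)-2-[3-(benzyloxy)-5-methoxybenzyl]oxirane | C1[C@H](O1)Cc1cc(OC)cc(OCc2ccccc2)c1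
F0 | step 6 | none | none
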